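The ring A–O–ring B ether of CNP0290892.0 is closed last by anodic coupling of an open dibromo/dichloro bisphenol; the full route is 15 steps with a longest linear sequence of 12.

**Plan**

- Enabling feature: in ring A (the catechol ring) the carbon bonded to the ring B oxygen lies ortho to the central phenolic OH. The carbon para to that OH carries the CH2CH2 bridge to ring D. This is the pattern an ortho C–O oxidative phenol coupling leaves behind.
- Cuts: (1) the ring A C–O(ring B) ether, which opens the 17-membered ring; (2) the central C–C bond of each CH2CH2 bridge (A/D and B/C; Wittig, then diimide); (3) the ring C O–C(ring D) ether (SNAr).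
- Forward order: ring B ylide plus o-vanillin (ring C), SNAr onto 2-fluorobenzaldehyde (ring D), ring A ylide, saturation and debenzylation give the open bisphenol. The macrocycle is the only ring made and it closes last, at the anode.
- Halogen roles: ring A travels as a 2,6-dibromophenol (acceptor, two equivalent ortho carbons) and ring B as a 2,6-dichlorophenol (oxygen donor). Afterwards the bromine left on ring A is exchanged for OMe, the chlorines are hydrogenolysed and the methyl ethers are cleaved.
- Stereochemistry: the target has no stereocentre. Alkene E/Z mixtures and the transient sp3 carbons of the dienones are all erased.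

Key step: step 12

Remark on the chemistry: the macrocycles are treated as conformationally mobile, with no stable planar-chiral form, as the descriptor-free target SMILES implies. The Wittig products are carried as E/Z mixtures, so their SMILES are written without alkene geometry.

Design remark: a 2-bromo-6-methoxyphenol on ring A would be easier to oxidise. However, guaiacol-type phenoxonium ions are normally captured at the methoxy-bearing ortho carbon (o-quinone monoketal formation) or slip to p-quinone methides. The locally symmetric dibromophenol removes this site problem and puts the closure on the established dihalophenol pattern. The price is one later copper-catalysed methoxylation.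

**Route**

Step 1
Reactants: 1 3,5-dichloro-4-hydroxybenzaldehyde
Product: 2 4-(benzyloxy)-3,5-dichlorobenzaldehyde
Conditions: BnBr, K2CO3, DMF, 60 °C
Reagents that add atoms: benzyl bromide, BrCc1ccccc1
Why: Williamson etherification; carbonate fully ionises the acidic dichlorophenol and the reactive benzylic halide makes up for the low nucleophilicity of the hindered phenoxide.

Step 2
Reactants: 2 4-(benzyloxy)-3,5-dichlorobenzaldehyde
Product: 3 [4-(benzyloxy)-3,5-dichlorophenyl]methanol
Conditions: NaBH4, MeOH–THF, 0 °C
Reagents that add atoms: none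
Why: Borohydride reduction of an aromatic aldehyde, to which aryl chlorides and the benzyl ether are inert.

Step 3
Reactants: 3 [4-(benzyloxy)-3,5-dichlorophenyl]methanol
Product: 4 {[4-(benzyloxy)-3,5-dichlorophenyl]methyl}triphenylphosphonium bromide (ring B salt)
Conditions: PPh3·HBr, MeCN, reflux
Reagents that add atoms: triphenylphosphine hydrobromide, Br.c1ccc(cc1)P(c1ccccc1)c1ccccc1
Why: Direct phosphonium salt formation from a benzylic alcohol (acid-promoted nucleophilic substitution); the alcohol oxygen is the most basic site, so the weakly basic aryl benzyl ether should stay intact.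

Step 4
Reactants: 4 ring B salt; 5 o-vanillin (2-hydroxy-3-methoxybenzaldehyde)
Product: 7 2-{2-[4-(benzyloxy)-3,5-dichlorophenyl]ethenyl}-6-methoxyphenol (E/Z mixture), via ring B ylide 6 (not isolated)
Conditions: KOtBu (2.2 equiv), THF, 0 °C to reflux; then 1 M HCl
Reagents that add atoms: none
Why: Wittig olefination with a semi-stabilised benzylide; the second equivalent of base holds the aldehyde partner as its phenoxide, a variant well known for salicylaldehydes, and the alkene geometry does not matter because step 10 saturates it.

Step 5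
Reactants: 7 stilbene phenol; 8 2-fluorobenzaldehyde
Product: 9 2-(2-{2-[4-(benzyloxy)-3,5-dichlorophenyl]ethenyl}-6-methoxyphenoxy)benzaldehyde
Conditions: K2CO3, DMF, 110 °C, N2
Reagents that add atoms: none
Why: SNAr diaryl ether synthesis; the ortho-formyl group activates the C–F bond through a Meisenheimer adduct, the electron-rich phenoxide of 7 is a competent nucleophile, and the unactivated aryl chlorides do not react.

Step 6
Reactants: 10 3,5-dibromo-4-hydroxybenzaldehyde
Product: 11 4-(benzyloxy)-3,5-dibromobenzaldehyde
Conditions: BnBr, K2CO3, DMF, 60 °C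
Reagents that add atoms: benzyl bromide, BrCc1ccccc1
Why: Williamson etherification, as in step 1.

Step 7
Reactants: 11 4-(benzyloxy)-3,5-dibromobenzaldehyde
Product: 12 [4-(benzyloxy)-3,5-dibromophenyl]methanol
Conditions: NaBH4, MeOH–THF, 0 °C
Reagents that add atoms: none
Why: Borohydride reduction of the aldehyde, which leaves aryl bromides untouched.

Step 8
Reactants: 12 [4-(benzyloxy)-3,5-dibromophenyl]methanol
Product: 13 {[4-(benzyloxy)-3,5-dibromophenyl]methyl}triphenylphosphonium bromide (ring A salt)
Conditions: PPh3·HBr, MeCN, reflux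
Reagents that add atoms: triphenylphosphine hydrobromide, Br.c1ccc(cc1)P(c1ccccc1)c1ccccc1
Why: Direct phosphonium salt formation from the benzylic alcohol, as in step 3.

Step 9
Reactants: 9 ring B–C–D aldehyde; 13 ring A salt
Product: 15 bis-stilbene carrying all four rings (ring A 4-benzyloxy-3,5-dibromo; ring B 4-benzyloxy-3,5-dichloro; E/Z mixtures at both alkenes), via ring A ylide 14 (not isolated)
Conditions: KOtBu (1.1 equiv), THF, 0 °C to rt
Reagents that add atoms: none
Why: Wittig olefination; an alkoxide base generates the ylide without the halogen–metal exchange that an alkyllithium would cause at the aryl bromides.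

Step 10
Reactants: 15 bis-stilbene
Product: 16 open bis(bibenzyl) dibenzyl ether (both CH=CH units now CH2CH2)
Conditions: TsNHNH2 (excess, in portions), NaOAc, THF–H2O, reflux
Reagents that add atoms: none
Why: Diimide reduction; the concerted transfer of H2 touches only the C=C bonds, so the C–Br, C–Cl and O-benzyl bonds that Pd/H2 would break are kept.

Step 11
Reactants: 16 open bis(bibenzyl) dibenzyl ether
Product: 17 2,6-dibromo-4-[2-(2-{2-[2-(3,5-dichloro-4-hydroxyphenyl)ethyl]-6-methoxyphenoxy}phenyl)ethyl]phenol (seco bisphenol)
Conditions: BCl3, pentamethylbenzene, CH2Cl2, −78 °C; then H2O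
Reagents that add atoms: none
Why: Lewis-acid debenzylation with a non-basic cation scavenger; at −78 °C the benzyl ethers of the good-leaving dihalophenols cleave far faster than the ring C methyl ether, and aryl halides are unaffected.

Step 12
Reactants: 17 seco bisphenol
Product: 20 macrocyclic bromophenol (17-membered; ring A OH flanked by Br and by the new O–ring B bond; ring B 2,6-dichloro; ring C OMe), via bromo dienone 18 (not isolated), via methoxy dienone 19 (not isolated)
Conditions: glassy carbon anode, Pt cathode, undivided cell, controlled potential at the first anodic wave of 17 (located by cyclic voltammetry), about 2 F/mol, LiClO4 (0.1 M), MeOH–CH2Cl2 4:1, 1 mM, rt; evaporate; then Zn dust, AcOH–THF, rt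
Reagents that add atoms: methanol, CO (its methoxy group sits only in intermediate 19 and leaves again in the zinc step; nothing from it stays in 20)
Why: Anodic two-electron oxidation of the ring A 2,6-dibromophenol gives a phenoxonium-type species whose bromine-bearing ortho carbon is captured by the phenolic oxygen of ring B to give 18; methanol then adds to the para carbon with expulsion of bromide to give quinol ether 19, and zinc in acetic acid reductively ejects methanol and restores the ring A phenol of 20. The closest known reaction type is the anodic or Tl(NO3)3 oxidative C–O coupling of o,o'-dihalophenols followed by zinc reduction, which has been used to close isodityrosine-type macrocyclic diaryl ethers of comparable size. The single ring formed, the 17-membered macrocycle, closes end to end by intramolecular attack of the ring B oxygen on ring A at millimolar concentration. The sp3 carbons of 18 and 19 arise as racemates without control and vanish on rearomatisation, so the step leaves no stereocentre. It needs the right direction of coupling, C–O instead of C–C bonding and closure instead of oligomerisation: the lower oxidation potential of the dibromophenol and the easier loss of bromide than of chloride make ring A the acceptor, the two equivalent ortho carbons of ring A remove any site question, the halogen- or alkyl-blocked ortho and para carbons of both phenols leave C–C adducts no way to rearomatise, and dilution favours the ring. Methanol capture of uncyclised oxidised material gives only a quinol ether that the zinc step turns back into 17.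

Step 13
Reactants: 20 macrocyclic bromophenol
Product: 21 dichloro macrocycle with ring A as 2-aryloxy-6-methoxyphenol
Conditions: NaOMe (excess), CuBr (cat.), DMF–MeOH, 100 °C, N2; then 1 M HCl
Reagents that add atoms: sodium methoxide, [Na+].[O-]C
Why: Copper-catalysed Ullmann-type methoxylation of an o-bromophenol, the reaction type that turns 5-bromovanillin into syringaldehyde; aryl chlorides are far less reactive toward monovalent copper and should remain.

Step 14
Reactants: 21 dichloro macrocycle
Product: 22 macrocyclic dimethyl ether (ring B now an unsubstituted para-phenylene)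
Conditions: H2 (1–3 atm), 10% Pd/C, NaOAc, MeOH–EtOAc, rt
Reagents that add atoms: none
Why: Catalytic hydrodechlorination with a base to take up HCl, the usual way to strip blocking halogens after a dihalophenol coupling; no other reducible group is left.

Step 15
Reactants: 22 macrocyclic dimethyl ether
Product: 23 CNP0290892.0 (target)
Conditions: BBr3, CH2Cl2, −78 °C to rt; then H2O, work-up under N2
Reagents that add atoms: none
Why: BBr3 cleavage of aryl methyl ethers (boron complexation, then bromide attack at methyl); diaryl ethers are inert, so only the two OMe groups are lost.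

**Compound list**

| No. | Name | SMILES | Role |
|---|---|---|---|
| 1 | 3,5-dichloro-4-hydroxybenzaldehyde | O=Cc1cc(Cl)c(O)c(Cl)c1 | starting material |
| 2 | 4-(benzyloxy)-3,5-dichlorobenzaldehyde | O=Cc1cc(Cl)c(OCc2ccccc2)c(Cl)c1 | intermediate |
| 3 | [4-(benzyloxy)-3,5-dichlorophenyl]methanol | OCc1cc(Cl)c(OCc2ccccc2)c(Cl)c1 | intermediate |
| 4 | ring B phosphonium bromide | [Br-].Clc1cc(C[P+](c2ccccc2)(c2ccccc2)c2ccccc2)cc(Cl)c1OCc1ccccc1 | intermediate |
| 5 | o-vanillin | COc1cccc(C=O)c1O | starting material |
| 6 | ring B ylide (benzylidene triphenylphosphorane) | Clc1cc(C=P(c2ccccc2)(c2ccccc2)c2ccccc2)cc(Cl)c1OCc1ccccc1 | intermediate |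
| 7 | 2-{2-[4-(benzyloxy)-3,5-dichlorophenyl]ethenyl}-6-methoxyphenol (E/Z) | COc1cccc(C=Cc2cc(Cl)c(OCc3ccccc3)c(Cl)c2)c1O | intermediate |
| 8 | 2-fluorobenzaldehyde | O=Cc1ccccc1F | starting material |
| 9 | ring B–C–D aldehyde (E/Z) | COc1cccc(C=Cc2cc(Cl)c(OCc3ccccc3)c(Cl)c2)c1Oc1ccccc1C=O | intermediate |
| 10 | 3,5-dibromo-4-hydroxybenzaldehyde | O=Cc1cc(Br)c(O)c(Br)c1 | starting material |
| 11 | 4-(benzyloxy)-3,5-dibromobenzaldehyde | O=Cc1cc(Br)c(OCc2ccccc2)c(Br)c1 | intermediate |
| 12 | [4-(benzyloxy)-3,5-dibromophenyl]methanol | OCc1cc(Br)c(OCc2ccccc2)c(Br)c1 | intermediate |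
| 13 | ring A phosphonium bromide | [Br-].Brc1cc(C[P+](c2ccccc2)(c2ccccc2)c2ccccc2)cc(Br)c1OCc1ccccc1 | intermediate |
| 14 | ring A ylide | Brc1cc(C=P(c2ccccc2)(c2ccccc2)c2ccccc2)cc(Br)c1OCc1ccccc1 | intermediate |
| 15 | bis-stilbene (E/Z at both alkenes) | COc1cccc(C=Cc2cc(Cl)c(OCc3ccccc3)c(Cl)c2)c1Oc1ccccc1C=Cc1cc(Br)c(OCc2ccccc2)c(Br)c1 | intermediate |
| 16 | open bis(bibenzyl) dibenzyl ether | COc1cccc(CCc2cc(Cl)c(OCc3ccccc3)c(Cl)c2)c1Oc1ccccc1CCc1cc(Br)c(OCc2ccccc2)c(Br)c1 | intermediate |
| 17 | seco dibromo dichloro bisphenol | COc1cccc(CCc2cc(Cl)c(O)c(Cl)c2)c1Oc1ccccc1CCc1cc(Br)c(O)c(Br)c1 | intermediate |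
| 18 | macrocyclic 6-aryloxy-2,6-dibromocyclohexa-2,4-dienone (racemic) | O=C1C(Br)=CC2=CC1(Br)Oc1c(Cl)cc(cc1Cl)CCc1cccc(OC)c1Oc1ccccc1CC2 | intermediate |
| 19 | macrocyclic 2-aryloxy-6-bromo-4-methoxycyclohexa-2,5-dienone (racemic) | O=C1C(Br)=CC2(OC)C=C1Oc1c(Cl)cc(cc1Cl)CCc1cccc(OC)c1Oc1ccccc1CC2 | intermediate |
| 20 | macrocyclic bromophenol | Oc1c(Br)cc2cc1Oc1c(Cl)cc(cc1Cl)CCc1cccc(OC)c1Oc1ccccc1CC2 | intermediate |
| 21 | dichloro macrocyclic methoxyphenol | COc1cc2cc(c1O)Oc1c(Cl)cc(cc1Cl)CCc1cccc(OC)c1Oc1ccccc1CC2 | intermediate |
| 22 | macrocyclic dimethyl ether | COc1cc2cc(c1O)Oc1ccc(cc1)CCc1cccc(OC)c1Oc1ccccc1CC2 | intermediate |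
| 23 | CNP0290892.0 | Oc1cc2cc(c1O)Oc1ccc(cc1)CCc1cccc(O)c1Oc1ccccc1CC2 | target |

Total step count: 15. Longest linear sequence: 12 steps (steps 1–5, then 9–15).

**Steps most likely to fail**

**Step 12 (anodic macrocyclisation).**
- What may go wrong: intermolecular coupling may outrun ring closure. Electron transfer may occur from ring B or from the anisole-type ring C instead of ring A, which reverses or derails the coupling. Bromine formed at the anode from the released bromide may halogenate rings C and D.
- The fallback closes the same C–O bond by copper-catalysed Ullmann etherification instead of oxidation. It sets out from 5 and comes back at 23.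
- Purchased (4-benzyloxybenzyl)triphenylphosphonium chloride F1 is deprotonated (KOtBu, 2.2 equiv, THF) to its ylide F2. This condenses with 5 to the stilbene phenol F3.
- SNAr of F3 with 8 (K2CO3, DMF) gives the aldehyde F4.
- Purchased 3-bromo-4,5-dimethoxybenzaldehyde F5 is reduced (NaBH4) to the benzylic alcohol F6. This is converted with PPh3·HBr into the phosphonium bromide F7.
- The ylide F8 made from F7 (KOtBu, THF) reacts with F4 to give the bis-stilbene F9.
- Diimide saturation gives the bis(bibenzyl) F10, and BCl3 with pentamethylbenzene at −78 °C frees the ring B phenol F11.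
- Slow addition of F11 to CuI, N,N-dimethylglycine and Cs2CO3 in dioxane at 100 °C should join the unhindered 4-alkylphenol to the ring A bromide. This gives the macrocyclic trimethyl ether F12.
- BBr3 under the conditions of step 15 converts F12 into 23.

**Step 13 (methoxylation of the bromophenol).**
- What may go wrong: hydrodebromination may compete with C–O bond formation. The ring A phenoxide may arylate itself at a neighbouring ring B C–Cl bond (dioxin-type closure) under hot basic copper conditions.
- The fallback caps the phenol and brings in the oxygen through boron. It sets out from 20 and comes back at 23.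
- 20 is O-methylated (MeI, K2CO3, acetone) to the bromo anisole F13.
- Miyaura borylation (B2pin2, Pd(dppf)Cl2, KOAc, dioxane, 90 °C) is selective for C–Br over the hindered C–Cl bonds and gives the pinacol boronate F14.
- Oxidation (H2O2, NaOH, THF–H2O, 0 °C) gives the phenol F15.
- Hydrogenolysis as in step 14 gives the dechlorinated macrocycle F16, and BBr3 as in step 15 gives 23.

**Step 4 (Wittig reaction on the free phenol).**
- What may go wrong: phenoxide formation deactivates the aldehyde, and proton exchange quenches the ylide. Olefination may then stall.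
- The fallback reverses the order of ether formation and olefination. It sets out from 5 and comes back at 9, so it replaces steps 4 and 5.
- 5 is first arylated with purchased 2-fluorobenzonitrile F17 (K2CO3, DMF, 130 °C) to the aldehyde nitrile F18. Its two carbonyl-level groups are thereby differentiated.
- The aldehyde of F18 no longer has a neighbouring phenoxide. It reacts with ylide 6 (from 4, KOtBu, 1.1 equiv, THF) to give the stilbene nitrile F19.
- DIBAL-H (toluene, −78 °C) followed by aqueous HCl converts the nitrile into the aldehyde 9.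

Further compounds
F1 | step 12 | (4-benzyloxybenzyl)triphenylphosphonium chloride (purchased) | [Cl-].c1ccc(cc1)COc1ccc(C[P+](c2ccccc2)(c2ccccc2)c2ccccc2)cc1
F2 | step 12 | (4-benzyloxybenzylidene)triphenylphosphorane | c1ccc(cc1)COc1ccc(C=P(c2ccccc2)(c2ccccc2)c2ccccc2)cc1
F3 | step 12 | 2-{2-[4-(benzyloxy)phenyl]ethenyl}-6-methoxyphenol (E/Z) | COc1cccc(C=Cc2ccc(OCc3ccccc3)cc2)c1O
F4 | step 12 | 2-(2-{2-[4-(benzyloxy)phenyl]ethenyl}-6-methoxyphenoxy)benzaldehyde (E/Z) | COc1cccc(C=Cc2ccc(OCc3ccccc3)cc2)c1Oc1ccccc1C=O
F5 | step 12 | 3-bromo-4,5-dimethoxybenzaldehyde (purchased) | COc1cc(C=O)cc(Br)c1OC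
F6 | step 12 | (3-bromo-4,5-dimethoxyphenyl)methanol | COc1cc(CO)cc(Br)c1OC
F7 | step 12 | [(3-bromo-4,5-dimethoxyphenyl)methyl]triphenylphosphonium bromide | [Br-].COc1cc(C[P+](c2ccccc2)(c2ccccc2)c2ccccc2)cc(Br)c1OC
F8 | step 12 | (3-bromo-4,5-dimethoxybenzylidene)triphenylphosphorane | COc1cc(C=P(c2ccccc2)(c2ccccc2)c2ccccc2)cc(Br)c1OC
F9 | step 12 | bis-stilbene with ring A 3-bromo-4,5-dimethoxy and ring B 4-benzyloxy (E/Z) | COc1cccc(C=Cc2ccc(OCc3ccccc3)cc2)c1Oc1ccccc1C=Cc1cc(Br)c(OC)c(OC)c1
F10 | step 12 | saturated bis(bibenzyl) benzyl ether | COc1cccc(CCc2ccc(OCc3ccccc3)cc2)c1Oc1ccccc1CCc1cc(Br)c(OC)c(OC)c1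
F11 | step 12 | open bromo phenol for the Ullmann closure | COc1cccc(CCc2ccc(O)cc2)c1Oc1ccccc1CCc1cc(Br)c(OC)c(OC)c1
F12 | step 12 | macrocyclic trimethyl ether | COc1cc2cc(c1OC)Oc1ccc(cc1)CCc1cccc(OC)c1Oc1ccccc1CC2
F13 | step 13 | O-methyl ether of 20 (bromo anisole) | COc1c(Br)cc2cc1Oc1c(Cl)cc(cc1Cl)CCc1cccc(OC)c1Oc1ccccc1CC2
F14 | step 13 | ring A pinacol boronate | COc1c(B3OC(C)(C)C(C)(C)O3)cc2cc1Oc1c(Cl)cc(cc1Cl)CCc1cccc(OC)c1Oc1ccccc1CC2
F15 | step 13 | dichloro macrocycle with ring A 3-aryloxy-2-methoxyphenol | COc1c(O)cc2cc1Oc1c(Cl)cc(cc1Cl)CCc1cccc(OC)c1Oc1ccccc1CC2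
F16 | step 13 | dechlorinated isomeric dimethyl ether | COc1c(O)cc2cc1Oc1ccc(cc1)CCc1cccc(OC)c1Oc1ccccc1CC2
F17 | step 4 | 2-fluorobenzonitrile (purchased) | N#Cc1ccccc1F
F18 | step 4 | 2-(2-formyl-6-methoxyphenoxy)benzonitrile | COc1cccc(C=O)c1Oc1ccccc1C#N
F19 | step 4 | 2-(2-{2-[4-(benzyloxy)-3,5-dichlorophenyl]ethenyl}-6-methoxyphenoxy)benzonitrile (E/Z) | COc1cccc(C=Cc2cc(Cl)c(OCc3ccccc3)c(Cl)c2)c1Oc1ccccc1C#N
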